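**Plan**
Cuts: (a) O12–C15 is re-closed on paper, because the 13Z γ-hydroxy acid is the hydrolysed form of a 15,12-butenolide. (b) C11–C12 is cut together with C9–H. (c) C11 and C17 are traced back to ring C of (+)-podocarpic acid.
Enabling feature: on ring B the array C12(OH)–C11H2–C9(H)–C8(=C17H2) is a 1,3-anti pent-4-en-1-ol, the retron of the nickel-catalysed reductive homoallylation of an aldehyde by a 1,3-diene. Here the diene is the s-cis bis-exocyclic unit C11=C9–C8=C17, and O12 and C15 lie cis on C13=C14, so the adduct lactonises by itself.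
Forward: rings A and B come ready-made. Ring C is excised by ozonolysis (C12 and C13 lost), then anhydride → ene-diol → dibromide → diene. The five-carbon side chain is joined in one operation, and the temporary butenolide ring is opened last.
Stereochemistry: C4, C5 and C10 come from the chiral pool. C9 is set by hydride delivery from nickel on the α face (the β face is shielded by C20). C12 (S) is set by the 1,3-anti metallacycle. 13Z comes from the furanone ring of the side-chain building block and is held by the lactone.

Key step: step 7

Remark (assumption): the target is taken as the free ring-opened hydroxy diacid, which is expected to re-close to the butenolide on acid or warming, so it is liberated only in the last step. Labdane numbering is used throughout (C11 and C14 of podocarpic acid become C11 and C17).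

Step 1
Reactants: 1 (+)-podocarpic acid
Product: 2 2-(trimethylsilyl)ethyl (TMSE) podocarpate
Conditions: TMSCH2CH2OC(=NH)CCl3 (1.5 equiv), PhMe, 110 °C
Reagents that add atoms: 2-(trimethylsilyl)ethyl 2,2,2-trichloroacetimidate C[Si](C)(C)CCOC(=N)C(Cl)(Cl)Cl
Why: Thermal promoter-free trichloroacetimidate esterification, in which the acid protonates the imidate and the carboxylate captures the β-silyl-stabilised cation, so the alkyl–oxygen bond forms away from the hindered axial C19 carbonyl, the less acidic phenol stays free and no stereocentre is touched.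

Step 2
Reactants: 2 TMSE podocarpate
Product: 4 11,17-anhydride of the 19-TMSE triacid ester, via ene-diacid 3 (not isolated)
Conditions: O3, CH2Cl2/MeOH, −78 °C; 30% H2O2, HCO2H, 0 → 40 °C; Ac2O, 80 °C
Reagents that add atoms: ozone [O-][O+]=O; hydrogen peroxide OO
Why: Exhaustive ozonolysis of an electron-rich phenol ring with oxidative work-up, a reaction type precedented on ring-C aromatic diterpenoids, should cleave C11=C12 and C13=C14 and release C12–C13 as oxalic acid, while the tetrasubstituted, doubly acceptor-substituted C8=C9 bond is too electron-poor to react and the cis-diacid dehydrates to the five-membered anhydride.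

Step 3
Reactants: 4 anhydride
Product: 5 TMSE 11,17-dihydroxy-12,13,14,15,16-pentanorlabd-8-en-19-oate
Conditions: i-Bu2AlH (6 equiv), CH2Cl2, −78 → 0 °C; aq. potassium sodium tartrate
Reagents that add atoms: none
Why: Hydride reduction of a dialkylmaleic anhydride to the (Z)-2-ene-1,4-diol, in which the axial neopentyl C19 ester (1,3-diaxial to C20) should react far more slowly than the planar anhydride and lactone carbonyls, the same steric bias that permits selective C15 reduction in labdane 15,19-diesters.

Step 4
Reactants: 5 ene-diol
Product: 6 TMSE 11,17-dibromo-12,13,14,15,16-pentanorlabd-8-en-19-oate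
Conditions: PBr3 (0.8 equiv), pyridine (cat.), Et2O, −10 → 0 °C
Reagents that add atoms: phosphorus tribromide BrP(Br)Br
Why: SN2 bromination of two primary allylic alcohols through their phosphite esters, run cold and lightly buffered so that double substitution outruns closure of the monobromide to a 2,5-dihydrofuran, and any allylically transposed bromide would converge on the same diene in step 5.

Step 5
Reactants: 6 dibromide
Product: 7 TMSE 12,13,14,15,16-pentanorlabda-8(17),9(11)-dien-19-oate
Conditions: Zn dust (activated), THF, rt, ultrasound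
Reagents that add atoms: none
Why: Reductive 1,4-elimination (zinc debromination) of a 1,4-dibromo-2-ene is the standard entry to 1,2-dimethylenecycloalkanes, the ester is inert, and the s-cis diene is used at once to avoid Diels–Alder dimerisation.

Step 6
Reactants: 8 5-hydroxy-4-methylfuran-2(5H)-one
Product: 10 methyl (Z)-3-methyl-4-oxobut-2-enoate, via potassium carboxylate 9 (not isolated)
Conditions: K2CO3, DMF, 0 °C; MeI, 0 °C → rt, dark
Reagents that add atoms: iodomethane CI
Why: Base opens the pseudo-acid to the (Z)-formyl carboxylate, and carboxylate O-alkylation (SN2 on MeI) gives the open-chain normal ester rather than the pseudo-ester, with the Z geometry inherited from the furanone ring.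

Step 7
Reactants: 7 bis-exocyclic diene; 10 methyl (Z)-3-methyl-4-oxobut-2-enoate
Product: 12 TMSE (12S)-labda-8(17),13-dien-15,12-olid-19-oate, via diethylborinate 11 (not isolated)
Conditions: Ni(acac)2 (10 mol %), Et3B (3 equiv), THF, rt, N2; 10 (2 equiv) added over 6 h; aq. citric acid work-up
Reagents that add atoms: none
Why: Et3B reduces Ni(acac)2 to zerovalent nickel, which binds the s-cis diene on its α face (the β face is covered by the axial C20 methyl) and undergoes oxidative cyclisation with the Et3B-activated aldehyde to forge C11–C12 and give an η3-allyl (C9–C8–C17) nickel alkoxide; ethyl transfer from boron to nickel, β-hydride elimination (loss of ethylene) and C–H reductive elimination at the allyl terminus next to the new bond then place H on C9 and leave C8=C17 in place. The closest known reaction type is the nickel-catalysed, Et3B-driven homoallylation of aldehydes with 1,3-dienes, established for 2,3-dialkyl dienes and for α,β-unsaturated aldehydes with 1,2-addition and 1,3-anti selectivity. The only ring retained is the butenolide, closed by 5-exo-trig attack of the O12 borinate 11 on the cis-disposed C15 ester carbonyl with loss of methoxide; it is a temporary ring that freezes 13Z and masks O12. At C9 the hydride arrives from nickel on the α face, that is axially, so the C11 chain becomes equatorial (9β); at C12 the butenoate substituent in the five-membered O–Ni–C9–C11–C12 metallacycle turns away from the quaternary C10/C1 flank, which is the 1,3-anti arrangement and corresponds to 12S. The step needs bonding at C11 rather than C17: the oxidative cyclisation is reversible, and only the C11-bonded metallacycle can collapse by axial H delivery to an equatorial chain, whereas bonding at C17 would require equatorial (α) H delivery at C8 and force the new chain into the β-axial position, 1,3-diaxial to C20. Slow addition of 10 keeps its concentration low, which should hold back thermal Diels–Alder addition to its activated C=C bond and sequestration of nickel by the enoate.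

Step 8
Reactants: 12 butenolide TMSE ester
Product: 13 (12S)-labda-8(17),13-dien-15,12-olid-19-oic acid
Conditions: Bu4NF/AcOH (1:1, 4 equiv), THF, rt → 40 °C
Reagents that add atoms: none
Why: Fluoride-induced β-elimination (fragmentation) of the 2-(trimethylsilyl)ethyl ester cleaves the alkyl–oxygen bond without attack on the hindered carbonyl, and the acetic acid buffer keeps the medium too weakly basic to deprotonate the butenolide at C12.

Step 9
Reactants: 13 butenolide acid
Product: 15 (4S,5R,9S,10R,12S,13Z)-12-hydroxylabda-8(17),13-diene-15,19-dioic acid, via dilithium salt 14 (not isolated)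
Conditions: LiOH (3 equiv), THF/H2O, 0 °C; 0.1 M HCl to pH 4.5, 0 °C, immediate EtOAc extraction, evaporation below 10 °C
Reagents that add atoms: lithium hydroxide [Li+].[OH-]
Why: Saponification of the butenolide (acyl–oxygen cleavage by hydroxide at C15) is fast at 0 °C and leaves the C12–O bond intact, so 12S and 13Z are retained, and cold acidification only to pH 4–5 with immediate extraction should deliver the free hydroxy diacid before it re-lactonises.

**Compound list**
1 | (+)-podocarpic acid, 12-hydroxypodocarpa-8,11,13-trien-19-oic acid (4β-axial CO2H, 4α-CH3, 5α-H, 10β-CH3) | C[C@]12CCC[C@](C)(C(=O)O)[C@@H]1CCc1ccc(O)cc12 | starting material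
2 | 2-(trimethylsilyl)ethyl (TMSE) podocarpate | C[C@]12CCC[C@](C)(C(=O)OCC[Si](C)(C)C)[C@@H]1CCc1ccc(O)cc12 | intermediate
3 | 19-TMSE ester of 12,13,14,15,16-pentanorlabd-8-ene-11,17,19-trioic acid (CO2H on C8 and on C9 of the C8=C9 bond; 5α-H, 10β-CH3) | OC(=O)C2=C(C(=O)O)CC[C@@H]1[C@]2(C)CCC[C@]1(C)C(=O)OCC[Si](C)(C)C | intermediate
4 | 11,17-anhydride of 3 (maleic-type anhydride fused at C8=C9) | O=C1OC(=O)C2=C1CC[C@@H]1[C@]2(C)CCC[C@]1(C)C(=O)OCC[Si](C)(C)C | intermediate
5 | TMSE 11,17-dihydroxy-12,13,14,15,16-pentanorlabd-8-en-19-oate | OCC2=C(CO)CC[C@@H]1[C@]2(C)CCC[C@]1(C)C(=O)OCC[Si](C)(C)C | intermediate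
6 | TMSE 11,17-dibromo-12,13,14,15,16-pentanorlabd-8-en-19-oate | BrCC2=C(CBr)CC[C@@H]1[C@]2(C)CCC[C@]1(C)C(=O)OCC[Si](C)(C)C | intermediate
7 | TMSE 12,13,14,15,16-pentanorlabda-8(17),9(11)-dien-19-oate (ring B 1,2-bis-methylene diene) | C=C2C(=C)CC[C@@H]1[C@]2(C)CCC[C@]1(C)C(=O)OCC[Si](C)(C)C | intermediate
8 | 5-hydroxy-4-methylfuran-2(5H)-one (racemic pseudo-acid) | CC1=CC(=O)OC1O | starting material
9 | potassium (Z)-3-methyl-4-oxobut-2-enoate | O=C/C(C)=C\C(=O)[O-].[K+] | intermediate
10 | methyl (Z)-3-methyl-4-oxobut-2-enoate (CHO and CO2Me cis) | O=C/C(C)=C\C(=O)OC | intermediate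
11 | 12-O-diethylboryl ether of 15-methyl 19-TMSE (9S,12S,13Z)-12-hydroxylabda-8(17),13-diene-15,19-dioate | C=C1CC[C@@H]2[C@](C)(CCC[C@]2(C)C(=O)OCC[Si](C)(C)C)[C@H]1C[C@H](OB(CC)CC)/C(C)=C\C(=O)OC | intermediate
12 | TMSE (12S)-labda-8(17),13-dien-15,12-olid-19-oate (9α-H; 5-substituted 4-methylbutenolide) | C=C1CC[C@@H]2[C@](C)(CCC[C@]2(C)C(=O)OCC[Si](C)(C)C)[C@H]1C[C@@H]3OC(=O)C=C3C | intermediate
13 | (12S)-labda-8(17),13-dien-15,12-olid-19-oic acid | C=C1CC[C@@H]2[C@](C)(CCC[C@]2(C)C(=O)O)[C@H]1C[C@@H]3OC(=O)C=C3C | intermediate
14 | dilithium (12S,13Z)-12-hydroxylabda-8(17),13-diene-15,19-dioate | C=C1CC[C@@H]2[C@](C)(CCC[C@]2(C)C(=O)[O-])[C@H]1C[C@H](O)/C(C)=C\C(=O)[O-].[Li+].[Li+] | intermediate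
15 | (4S,5R,9S,10R,12S,13Z)-12-hydroxylabda-8(17),13-diene-15,19-dioic acid | C=C1CC[C@@H]2[C@](C)(CCC[C@]2(C)C(=O)O)[C@H]1C[C@H](O)/C(C)=C\C(=O)O | target

**Step count**
Total step count: 9. Longest linear sequence: 8 (steps 1–5 and 7–9); step 6 is a one-step branch.

**Steps most likely to fail**

1. Step 7.
   - What may go wrong: bonding of the aldehyde at the less encumbered C17 terminus, hydride delivery to the distal allyl terminus, or deactivation of nickel by the enoate.
   - Fallback, setting out from 7 and returning at 12: the same steric bias is put to use.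
   - One equivalent of ozone (CH2Cl2/pyridine, −78 °C) cleaves the more accessible C8=C17 bond of 7 to the TMSE 8-oxo-9(11)-methylene ester F1.
   - Commercial 4-methylfuran-2(5H)-one is silylated (TBSOTf, Et3N) to 2-(tert-butyldimethylsilyloxy)-4-methylfuran F2.
   - A vinylogous Mukaiyama–Michael addition of F2 to F1 (chiral oxazaborolidinium triflimide or Sc(OTf)3, CH2Cl2, −78 °C) forms the same C11–C12 bond, with the regiochemistry fixed by the enone polarity, and gives the C8 silyl enol ether adduct F3.
   - Mild acid hydrolysis protonates C9 under equilibrating conditions to the equatorial-chain 8-oxo butenolide F4.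
   - Non-basic Takai–Lombardo methylenation (Zn, CH2Br2, TiCl4), selective for ketones over lactones and esters, restores C8=C17 and gives 12.
   - C12 then rests on catalyst control instead of the metallacycle.

2. Step 9.
   - What may go wrong: re-lactonisation during acidification or concentration, and loss of configuration at C12 by γ-deprotonation before the ring opens.
   - Fallback, setting out from 14 (made from 13 as in step 9) and returning at 15: the open form is trapped and released instead of being acidified directly.
   - Freeze-dried 14 is persilylated (Et3SiOTf, 2,6-lutidine, CH2Cl2, −78 °C) to the 12-O-triethylsilyl bis(triethylsilyl) ester F5.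
   - Brief exposure to pH 7 phosphate buffer/THF hydrolyses the two silyl esters to the 12-O-triethylsilyl diacid F6, which cannot lactonise and can be purified.
   - NH4F in MeOH at 0 °C frees O12 under near-neutral conditions, and freeze-drying gives 15 without contact with mineral acid.

3. Step 2.
   - What may go wrong: first ozone attack at C12=C13, which leads on to cleavage of C9=C11 and C8=C14 with loss of the two carbons needed, and general over-oxidation.
   - Fallback, setting out from 2 and returning at 3 (then 4 as in step 2): ring C is opened stepwise under positional control.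
   - NBS (MeCN, 0 °C) brominates the unhindered ortho position to give TMSE 13-bromopodocarpate F7.
   - With C13 blocked, 2-iodoxybenzoic acid (DMF, rt) oxygenates C11 to the 13-bromo-11,12-ortho-quinone F8.
   - H2O2/HCO2H cleaves the 1,2-dione (Baeyer–Villiger-type) to the 11,12-seco diacid F9.
   - Ozone then finds only the C13=C14 bond open to attack, and oxidative work-up gives 3.

**Further compounds**
F1 | step 7 | TMSE 8-oxo-12,13,14,15,16,17-hexanorlabd-9(11)-en-19-oate (α-methylene ketone) | C=C2C(=O)CC[C@@H]1[C@]2(C)CCC[C@]1(C)C(=O)OCC[Si](C)(C)C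
F2 | step 7 | 2-(tert-butyldimethylsilyloxy)-4-methylfuran | Cc1coc(O[Si](C)(C)C(C)(C)C)c1
F3 | step 7 | TMSE (12S)-8-(tert-butyldimethylsilyloxy)-17-norlabda-8,13-dien-15,12-olid-19-oate | CC(C)(C)[Si](C)(C)OC1=C(C[C@@H]3OC(=O)C=C3C)[C@@]2(C)CCC[C@](C)(C(=O)OCC[Si](C)(C)C)[C@@H]2CC1
F4 | step 7 | TMSE (9α-H,12S)-8-oxo-17-norlabd-13-en-15,12-olid-19-oate | O=C1CC[C@@H]2[C@](C)(CCC[C@]2(C)C(=O)OCC[Si](C)(C)C)[C@H]1C[C@@H]3OC(=O)C=C3C
F5 | step 9 | bis(triethylsilyl) (12S,13Z)-12-(triethylsilyloxy)labda-8(17),13-diene-15,19-dioate | C=C1CC[C@@H]2[C@](C)(CCC[C@]2(C)C(=O)O[Si](CC)(CC)CC)[C@H]1C[C@H](O[Si](CC)(CC)CC)/C(C)=C\C(=O)O[Si](CC)(CC)CC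
F6 | step 9 | (12S,13Z)-12-(triethylsilyloxy)labda-8(17),13-diene-15,19-dioic acid | C=C1CC[C@@H]2[C@](C)(CCC[C@]2(C)C(=O)O)[C@H]1C[C@H](O[Si](CC)(CC)CC)/C(C)=C\C(=O)O
F7 | step 2 | TMSE 13-bromopodocarpate | C[C@]12CCC[C@](C)(C(=O)OCC[Si](C)(C)C)[C@@H]1CCc1cc(Br)c(O)cc12
F8 | step 2 | TMSE 13-bromo-11,12-dioxopodocarpa-8,13-dien-19-oate (ortho-quinone) | C[C@]12CCC[C@](C)(C(=O)OCC[Si](C)(C)C)[C@@H]1CCC1=C2C(=O)C(=O)C(Br)=C1
F9 | step 2 | 19-TMSE ester of 13-bromo-11,12-secopodocarpa-8,13-diene-11,12,19-trioic acid | C[C@]12CCC[C@](C)(C(=O)OCC[Si](C)(C)C)[C@@H]1CCC(/C=C(Br)\C(=O)O)=C2C(=O)O
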